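| flask | starting material | reagent | target | time |
|---|---|---|---|---|
| blue | 0.150 M | 0.165 M |  |  |
| ochre | 0.0900 M | 0.105 M |  |  |
| amber | 0.150 M | 0.165 M | 0.0750 M |  |
| violet | 0.150 M | 0.0830 M |  |  |
| green | 0.380 M | 0.410 M |  | 35 min |
- blue run (time / min: [target] / M): 1.4: 7 × 10⁻⁴; 2.2: 6 × 10⁻⁴; 3.5: 0.0018; 5.6: 0.0041; 8.8: 0.0107; 14: 0.0219; 22: 0.0330; 35: 0.0424
- ochre run (time / min: [target] / M): 1.4: 0; 2.2: 0; 3.5: 8 × 10⁻⁴; 5.6: 0.0031; 8.8: 0.0052; 14: 0.0086; 22: 0.0150; 35: 0.0198
- amber run (time / min: [target] / M): 1.4: 0.0725; 2.2: 0.0717; 3.5: 0.0717; 5.6: 0.0712; 8.8: 0.0736; 14: 0.0740; 22: 0.0760; 35: 0.0753
- violet run (time / min: [target] / M): 1.4: 0.0010; 2.2: 0.0022; 3.5: 0; 5.6: 0.0026; 8.8: 0.0041; 14: 0.0101; 22: 0.0183; 35: 0.0238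

(readings scatter by 8 × 10⁻⁴ M)
- Overall: starting material + reagent -> target.
- Constant volume, constant temperature.
- "The second partner" is reagent.
- An order is taken over about fifteen percent of the charge, up and down.
* apparent order in [reagent] of the starting rate, round the charge of the blue run (the rate where two percent of its starting material have turned into target)
* apparent order in [starting material] of the starting rate, round the charge of the blue run (the rate where two percent of its starting material have turned into target) (one fixed amount of target, the same in the runs compared)
* target in the green run at 35 min, as a share of the starting material charged
* which of these the readings show (the substrate pairs with itself / the product decays / the product binds the substrate)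

At early times the blue run lags: it holds 0.0018 M of target at 3.5 min and 0.0107 M at 8.8 min. Over those same minutes the amber run sinks from its charged 0.0750 M to 0.0712 M at 5.6 min, so target is being lost while it is made. We count that loss by hand, before any computer fit. If target leaves its own making undisturbed, amber minus blue is what remains of the charged target, and the logarithm of charged over remaining is the number of target lifetimes in the run, the number of times a target's mean lifetime fits into the time:

lifetimes in 35 min = ln(0.0750 M / 0.0329 M) = 0.824

Now we build the green run up. In green the starting material is the limiting reagent, so we count shares of it. First the main step alone: with nearly equal partners, made over left grows in proportion to the charge.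

blue, made over left = 0.394
green share = 50.0%

Then the loss. Target made steadily over the run survives by a share that follows from the lifetimes, so the blue reading understates what was made.

share kept = (1 − exp(−lifetimes)) / lifetimes = 0.681
blue, made over left, loss restored = 0.709
green share = 43.8%

Then the rest, whatever lies behind the lag. We do not model it; we read from ochre against blue how fast made over left really grows with the charge.

ochre, made over left, loss restored = 0.477
power of the charge = 0.777
green share = 40.4%

So our reckoning commits to 40.4%. The forecast differs, at 36%, with the product decays as its choice and orders 1 in reagent and 0.85 in starting material. It took the reagent order from violet, which gives “about half the target at late times”.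

The green run gives 39.4%, the readings show that the product decays, and the starting-rate orders are 0.58 in reagent and 0.62 in starting material.

    starting material → intermediate (0.08220 /min)
    intermediate + reagent → target (0.2238 /M/min)
    intermediate → side product (0.01170 /min)
    target → decomposed product (0.02388 /min)

In the green run the starting material turned into the intermediate from the start, and the intermediate went on with the reagent at 0.0918 /min at the charge, faster than its branch to side product at 0.0117 /min. Target decayed while it was being made: at 35 min the green run held 0.150 M, and our hand count of 0.824 lifetimes in 35 min, itself a reading with its scatter, reckons that as a loss of about 0.00353 M/min, against about 5.60 × 10⁻⁴ M/min reckoned the same way for the 0.0238 M read in the violet run at that time.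

The numbers in the tables were computed with constants of no real substance; the scatter is artificial.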